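**Plan**
1. Briarane numbering is used: ring A = cyclohexane C1, C10–C14; ring B = ten-membered ring C1–C10; lactone = C7, C8, C17, C19; C15 = CH3 on C1, C16 = exocyclic CH2 on C5, C20 = epoxide CH2.
2. Cuts, last-formed bond first: C6–Cl; C5–C6 (Nozaki–Hiyama–Kishi closure of ring B); C11–O and C14–O (ozonolysis and Baeyer–Villiger oxidation of an etheno bridge); C8–C17 (Reformatsky lactone closure); C8–C9 (NHK coupling); C9–C10 (methylenation); then C13–C14 together with C11–C12 by a [4+2] cycloaddition of a cyclohexa-2,4-dienone with vinyl isovalerate.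
3. Enabling feature: on ring A the oxygens on C11, C12 and C14 are all cis and C13 is a bare CH2, so ring A is a latent bicyclo[2.2.2]octene. C14 and C11 are tied by a temporary –C(CH3)=CH– bridge and C12–C13 is the enol ester; cleaving the bridge turns its C(CH3) into the C14 acetate and its CH into the C11 oxygen.
4. Forward: Birch reduction–methylation of an anisic amide (C1), side chain C2–C5/C16, dienone, [4+2] (ring A), C9, lactone, bridge excision and epoxide, ring B by NHK, chloride.
5. Stereochemistry: C1 from the prolinol-ether auxiliary; C2 by CBS reduction; C11, C12, C14 from the cycloaddition; C10 by equilibration; C7 from (S)-glyceraldehyde acetonide; C9 and C6 by ligand-controlled chromium additions (C6 then inverted by chloride); C8 and C17 from the chelated Reformatsky closure.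

Key step: step 10

Remark: the sense of induction of the Birch alkylation (step 2) and of the ligand-controlled chromium additions (steps 16 and 29) is assumed to follow the established models; if it were opposite, the enantiomer of the auxiliary or ligand would be used with no other change.

**Route**

Step 1
Reactants: 1 2-methoxy-5-methylbenzoic acid; 2 (R)-2-(methoxymethyl)pyrrolidine
Product: 4 (2-methoxy-5-methylphenyl)[(2R)-2-(methoxymethyl)pyrrolidin-1-yl]methanone, via acid chloride 3 (not isolated)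
Conditions: SOCl2, DMF (cat.), toluene, 70 °C; then 2, Et3N, CH2Cl2, 0 °C
Reagents that add atoms: none
Why: Amide formation through the acid chloride attaches the chiral auxiliary; no stereocentre is formed.

Step 2
Reactants: 4 benzamide
Product: 5 [(1S)-2-methoxy-1,5-dimethylcyclohexa-2,5-dien-1-yl][(2R)-2-(methoxymethyl)pyrrolidin-1-yl]methanone
Conditions: K, NH3 (l), THF, t-BuOH (1 equiv), −78 °C; then MeI, −78 °C
Reagents that add atoms: iodomethane (CI)
Why: Birch reduction–alkylation: the chelated potassium amide enolate should be methylated on the face away from the pyrrolidine substituent, setting quaternary C1.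

Step 3
Reactants: 5 Birch product; 6 (4-iodobut-1-yn-1-yl)trimethylsilane
Product: 8 1-[(1S)-2-methoxy-1,5-dimethylcyclohexa-2,5-dien-1-yl]-5-(trimethylsilyl)pent-4-yn-1-one, via alkyllithium 7 (not isolated)
Conditions: 6, t-BuLi (2 equiv), Et2O, −78 °C; then 5, −78 → 0 °C; aq NH4Cl
Reagents that add atoms: none
Why: Organolithium addition to a tertiary amide should stop at the chelated tetrahedral lithium alkoxide, which gives the C2 ketone on work-up and releases the auxiliary.

Step 4
Reactants: 8 ketone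
Product: 9 (1S)-1-[(1R)-2-methoxy-1,5-dimethylcyclohexa-2,5-dien-1-yl]-5-(trimethylsilyl)pent-4-yn-1-ol
Conditions: (R)-Me-CBS oxazaborolidine (20 mol%), catecholborane, toluene, −78 °C
Reagents that add atoms: none
Why: Corey–Bakshi–Shibata reduction: the quaternary C1 side is the large group, so the (R)-catalyst should deliver hydride to give the (S)-carbinol at C2 under reagent control.

Step 5
Reactants: 9 alcohol
Product: 10 2-methylpropanoate (isobutyrate) of 9
Conditions: isobutyryl chloride, pyridine, DMAP (cat.), CH2Cl2, 0 °C → rt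
Reagents that add atoms: 2-methylpropanoyl chloride (CC(C)C(Cl)=O)
Why: DMAP-catalysed acylation installs the C2 isobutyrate of the target before any other ester is present.

Step 6
Reactants: 10 enol ether
Product: 11 (1S)-1-[(1R)-1,3-dimethyl-6-oxocyclohex-2-en-1-yl]-5-(trimethylsilyl)pent-4-yn-1-yl 2-methylpropanoate
Conditions: 1 M HCl, THF, 0 °C
Reagents that add atoms: water (O)
Why: Mild acid hydrolysis of the methyl enol ether unmasks the C10 ketone; the C14=C(CH3) double bond cannot move into conjugation through quaternary C1.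

Step 7
Reactants: 11 ketone
Product: 12 5-[(benzyloxy)methyl] derivative of 11 (both C11 epimers)
Conditions: LiN(i-Pr)2, THF, −78 °C; then BnOCH2Cl, DMPU, −78 → −40 °C
Reagents that add atoms: benzyl chloromethyl ether (ClCOCc1ccccc1)
Why: Alkylation of the lithium enolate at C11, the only enolisable position, introduces C20; the new centre is removed in step 8.

Step 8
Reactants: 12 alkylated ketone
Product: 14 (1S)-1-[(1R)-5-[(benzyloxy)methyl]-1,3-dimethyl-6-oxocyclohexa-2,4-dien-1-yl]-5-(trimethylsilyl)pent-4-yn-1-yl 2-methylpropanoate, via selenide 13 (not isolated)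
Conditions: LiN(i-Pr)2, THF, −78 °C; PhSeBr; then H2O2, pyridine, CH2Cl2, 0 °C
Reagents that add atoms: none
Why: α-Selenenylation and selenoxide syn-elimination, which avoids forming an enol ether toward C20, should give the linearly conjugated 2,4-dienone, whose 2,4,6,6-substitution suppresses dimerisation.

Step 9
Reactants: 15 3-methylbutanoic acid; 16 vinyl acetate
Product: 17 vinyl 3-methylbutanoate (vinyl isovalerate)
Conditions: Pd(OAc)2 (cat.), KOH (cat.), neat 16, rt
Reagents that add atoms: none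
Why: Palladium-catalysed transvinylation of a carboxylic acid with vinyl acetate.

Step 10
Reactants: 14 dienone; 17 vinyl isovalerate
Product: 18 bicyclo[2.2.2]octenone adduct (C12 isovalerate endo, C2 side chain syn to the etheno bridge)
Conditions: 17 (neat, large excess), BHT (cat.), sealed tube, 130 °C
Reagents that add atoms: none
Why: Thermal inverse-electron-demand Diels–Alder reaction: the s-cis diene C14=C(CH3)–CH=C11 locked in the dienone and the enol ester C13H2=C12H–O combine in one concerted suprafacial step that forms C13–C14 and C12–C11 and closes ring A (C1, C14, C13, C12, C11, C10) by [4+2] closure as one ring of a bicyclo[2.2.2]octenone. The closest known reaction type is the cycloaddition of 6,6-disubstituted cyclohexa-2,4-dienones and masked o-benzoquinones with enol ethers and enol esters. C14 and C11 become bridgeheads whose new bonds are necessarily cis; C12 should take the ester endo, syn to the etheno bridge, by secondary orbital overlap; and the dienophile should approach the diene face that carries the C1 methyl, anti to the branched C2 side chain, which fixes all three centres relative to C1. The regiochemistry (CH2 to C14, oxygen-bearing carbon to C11) follows from the large LUMO coefficient at the δ-carbon C14 of the dienone and the large HOMO coefficient at the CH2 of the enol ester. The step needs chemoselectivity over dienone dimerisation and over the tethered alkyne; the 2,4,6,6-substitution blocks the former, and the trimethylsilyl cap and the excess of vinyl ester the latter.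

Step 11
Reactants: 18 adduct
Product: 19 methylidene compound (C10=C9H2)
Conditions: Tebbe reagent Cp2Ti(μ-Cl)(μ-CH2)AlMe2, pyridine (cat.), THF/toluene, −40 → 0 °C
Reagents that add atoms: Tebbe reagent, drawn in the open form Cp2Ti(Cl)CH2AlMe2 (C[Al](C)C[Ti](Cl)(C1C=CC=C1)C1C=CC=C1)
Why: Tebbe methylenation is chosen because the non-enolisable C10 ketone lies between two quaternary carbons; at low temperature the titanocene methylidene Cp2Ti=CH2 should react with the ketone and spare the two esters.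

Step 12
Reactants: 19 methylidene compound
Product: 20 primary alcohol at C9 (both C10 epimers)
Conditions: 9-BBN, THF, 0 °C → rt; then H2O2, aq NaHCO3, 0 °C
Reagents that add atoms: hydrogen peroxide (OO)
Why: Hydroboration–oxidation with 9-BBN should select the 1,1-disubstituted exocyclic alkene over the trisubstituted bridge alkene and the silyl alkyne, and place boron on C9.

Step 13
Reactants: 20 alcohol
Product: 22 C9 aldehyde with C9 anti to the C2 side chain, via aldehyde epimer mixture 21 (not isolated)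
Conditions: Dess–Martin periodinane, NaHCO3, CH2Cl2, 0 °C → rt; then DBU (cat.), CH2Cl2, rt
Reagents that add atoms: none
Why: Dess–Martin oxidation followed by base equilibration of the only epimerisable centre: on the rigid bicycle the formyl group at C10 should prefer the position eclipsed with the C1 methyl and anti to the C2 side chain, which is the trans ring fusion of the target.

Step 14
Reactants: 23 (S)-2,2-dimethyl-1,3-dioxolane-4-carbaldehyde
Product: 24 (R)-4-ethynyl-2,2-dimethyl-1,3-dioxolane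
Conditions: dimethyl (1-diazo-2-oxopropyl)phosphonate, K2CO3, MeOH, 0 °C → rt
Reagents that add atoms: dimethyl (1-diazo-2-oxopropyl)phosphonate (COP(=O)(OC)C(=[N+]=[N-])C(C)=O)
Why: Ohira–Bestmann (Seyferth–Gilbert) homologation converts the aldehyde into the terminal alkyne without epimerisation of the adjacent centre (future C7).

Step 15
Reactants: 24 alkyne
Product: 26 (S)-4-(1-iodoethenyl)-2,2-dimethyl-1,3-dioxolane, via vinylsilane 25 (not isolated)
Conditions: [Cp*Ru(MeCN)3]PF6 (cat.), Et3SiH, CH2Cl2, 0 °C; then NIS, 2,6-lutidine, MeCN, 0 °C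
Reagents that add atoms: N-iodosuccinimide (O=C1CCC(=O)N1I)
Why: Ruthenium-catalysed Markovnikov hydrosilylation of the terminal alkyne and ipso-iododesilylation should give the 2-iodo-1-alkene.

Step 16
Reactants: 22 aldehyde; 26 vinyl iodide
Product: 27 (9S)-allylic alcohol, C9(OH)–C8(=CH2)–C7 acetonide
Conditions: CrCl2, NiCl2 (cat.), chiral N-[2-(4-isopropyl-4,5-dihydrooxazol-2-yl)phenyl]methanesulfonamide ligand, Et3N, THF, rt
Reagents that add atoms: none
Why: Nozaki–Hiyama–Kishi coupling: the alkenylchromium species (trivalent chromium) adds only to the aldehyde, and the chiral sulfonamide ligand on chromium should control the face and set C9.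

Step 17
Reactants: 27 alcohol
Product: 28 C9 acetate
Conditions: Ac2O, pyridine, DMAP (cat.), CH2Cl2, rt
Reagents that add atoms: acetic anhydride (CC(=O)OC(C)=O)
Why: Acetylation installs the C9 acetate of the target.

Step 18
Reactants: 28 acetonide
Product: 29 C6,C7-diol
Conditions: AcOH/H2O (4:1), 40 °C
Reagents that add atoms: none
Why: Acid hydrolysis of the terminal acetonide; esters, benzyl ether and silyl alkyne should be stable.

Step 19
Reactants: 29 diol
Product: 30 C6 tert-butyldiphenylsilyl ether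
Conditions: TBDPSCl, imidazole, CH2Cl2, 0 °C
Reagents that add atoms: tert-butyl(chloro)diphenylsilane (CC(C)(C)[Si](Cl)(c1ccccc1)c1ccccc1)
Why: Selective silylation of the primary C6 hydroxyl with a group that survives BCl3 in step 24.

Step 20
Reactants: 30 secondary alcohol
Product: 31 C7 2-bromopropanoate (either configuration at the bromide carbon)
Conditions: 2-bromopropanoyl bromide, pyridine, CH2Cl2, −20 °C
Reagents that add atoms: 2-bromopropanoyl bromide (CC(Br)C(Br)=O)
Why: Acylation of the C7 hydroxyl attaches C17, C18 and C19 as the Reformatsky precursor.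

Step 21
Reactants: 31 diene
Product: 32 tricarbonyl compound (C14 acetyl, C11 formyl, C8 ketone)
Conditions: O3, CH2Cl2, −78 °C (Sudan red indicator); then Me2S, −78 °C → rt
Reagents that add atoms: ozone ([O-][O+]=O)
Why: Ozonolysis should cleave the etheno bridge to the C14 acetyl and C11 formyl groups and the C8 methylidene to the C8 ketone, while the silyl alkyne and the arenes react much more slowly.

Step 22
Reactants: 32 bromo ester
Product: 33 β-hydroxy-γ-lactone (C7–O–C19(=O)–C17H(CH3)–C8(OH))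
Conditions: Zn dust (TMSCl-activated), THF, rt, high dilution; aq NH4Cl
Reagents that add atoms: none
Why: Intramolecular Reformatsky reaction (the classical cardenolide lactone closure): in the chelated zinc enolate the large C9 substituent of the C8 ketone should take the position trans to C6 on the forming five-membered ring, which places the C8 hydroxyl cis to C6, with the C17 methyl in the less hindered position trans to C9.

Step 23
Reactants: 33 lactone
Product: 35 C14 acetate with free tertiary C11 hydroxyl, via formate 34 (not isolated)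
Conditions: mCPBA, NaHCO3, CH2Cl2, rt; then KHCO3, MeOH, 0 °C
Reagents that add atoms: 3-chloroperbenzoic acid (OOC(=O)c1cccc(Cl)c1)
Why: Double Baeyer–Villiger oxidation with retention: secondary C14 migrates in the methyl ketone to give the C14 acetate, tertiary C11 migrates in the aldehyde to give a formate, and only that labile formate is then methanolysed.

Step 24
Reactants: 35 benzyl ether
Product: 36 C11,C20-diol
Conditions: BCl3, pentamethylbenzene, CH2Cl2, −78 °C
Reagents that add atoms: none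
Why: Lewis-acid debenzylation with a cation scavenger should spare the esters, the silyl ether and the alkyne.

Step 25
Reactants: 36 diol
Product: 38 C11,C20-epoxide, via mesylate 37 (not isolated)
Conditions: MsCl, Et3N, CH2Cl2, −20 °C; then DBU, rt
Reagents that add atoms: none
Why: Selective mesylation of the primary C20 hydroxyl and 3-exo-tet closure by the tertiary C11 alkoxide; C11 itself is not touched, so its configuration from step 10 is kept.

Step 26
Reactants: 38 epoxide
Product: 39 C6 alcohol with terminal alkyne C5≡C16H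
Conditions: TBAF, AcOH, THF, 0 °C → rt
Reagents that add atoms: none
Why: Buffered fluoride should remove the silyl ether and the alkynyl silane in one operation without acyl migration.

Step 27
Reactants: 39 alkyne
Product: 41 2-iodo-1-alkene (C5(I)=C16H2), via vinylsilane 40 (not isolated)
Conditions: [Cp*Ru(MeCN)3]PF6 (cat.), Et3SiH, CH2Cl2, 0 °C; then NIS, 2,6-lutidine, MeCN, 0 °C
Reagents that add atoms: N-iodosuccinimide (O=C1CCC(=O)N1I)
Why: Markovnikov hydrosilylation and iododesilylation as in step 15, under neutral conditions that the epoxide and the free hydroxyls should tolerate.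

Step 28
Reactants: 41 primary alcohol
Product: 42 C6 aldehyde
Conditions: Dess–Martin periodinane, NaHCO3, CH2Cl2, 0 °C
Reagents that add atoms: none
Why: Dess–Martin oxidation of the primary alcohol; the tertiary C8 hydroxyl is inert and the aldehyde is used at once.

Step 29
Reactants: 42 iodo aldehyde
Product: 43 (6R)-allylic alcohol with ring B closed
Conditions: CrCl2, NiCl2 (cat.), chiral N-[2-(4-isopropyl-4,5-dihydrooxazol-2-yl)phenyl]methanesulfonamide ligand, Et3N, THF, rt, high dilution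
Reagents that add atoms: none
Why: Intramolecular Nozaki–Hiyama–Kishi reaction closes the ten-membered ring at C5–C6 and gives the exocyclic methylene directly; the chiral sulfonamide ligand on chromium should set the 6R carbinol, syn to the C7 oxygen.

Step 30
Reactants: 43 allylic alcohol
Product: 44 target CNP0194902.1
Conditions: PPh3, hexachloroacetone, CH2Cl2, −20 → 0 °C
Reagents that add atoms: hexachloroacetone (ClC(Cl)(Cl)C(=O)C(Cl)(Cl)Cl)
Why: Appel-type chlorination: SN2 displacement of the oxyphosphonium should give the 6S chloride with inversion and without allylic transposition, and the tertiary alcohol does not react.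

**Compound list**

1 | 2-methoxy-5-methylbenzoic acid | COc1ccc(C)cc1C(=O)O | starting material
2 | (R)-2-(methoxymethyl)pyrrolidine | COC[C@H]1CCCN1 | starting material
3 | 2-methoxy-5-methylbenzoyl chloride | COc1ccc(C)cc1C(Cl)=O | intermediate
4 | (2-methoxy-5-methylphenyl)[(2R)-2-(methoxymethyl)pyrrolidin-1-yl]methanone | COC[C@H]1CCCN1C(=O)c1cc(C)ccc1OC | intermediate
5 | [(1S)-2-methoxy-1,5-dimethylcyclohexa-2,5-dien-1-yl][(2R)-2-(methoxymethyl)pyrrolidin-1-yl]methanone | COC[C@H]1CCCN1C(=O)[C@@]1(C)C=C(C)CC=C1OC | intermediate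
6 | (4-iodobut-1-yn-1-yl)trimethylsilane | C[Si](C)(C)C#CCCI | starting material
7 | [4-(trimethylsilyl)but-3-yn-1-yl]lithium | [Li]CCC#C[Si](C)(C)C | intermediate
8 | 1-[(1S)-2-methoxy-1,5-dimethylcyclohexa-2,5-dien-1-yl]-5-(trimethylsilyl)pent-4-yn-1-one | C[Si](C)(C)C#CCCC(=O)[C@@]1(C)C=C(C)CC=C1OC | intermediate
9 | (1S)-1-[(1R)-2-methoxy-1,5-dimethylcyclohexa-2,5-dien-1-yl]-5-(trimethylsilyl)pent-4-yn-1-ol | C[Si](C)(C)C#CCC[C@H](O)[C@@]1(C)C=C(C)CC=C1OC | intermediate
10 | (1S)-1-[(1R)-2-methoxy-1,5-dimethylcyclohexa-2,5-dien-1-yl]-5-(trimethylsilyl)pent-4-yn-1-yl 2-methylpropanoate | C[Si](C)(C)C#CCC[C@H](OC(=O)C(C)C)[C@@]1(C)C=C(C)CC=C1OC | intermediate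
11 | (1S)-1-[(1R)-1,3-dimethyl-6-oxocyclohex-2-en-1-yl]-5-(trimethylsilyl)pent-4-yn-1-yl 2-methylpropanoate | C[Si](C)(C)C#CCC[C@H](OC(=O)C(C)C)[C@@]1(C)C=C(C)CCC1=O | intermediate
12 | (1S)-1-[(1R)-5-[(benzyloxy)methyl]-1,3-dimethyl-6-oxocyclohex-2-en-1-yl]-5-(trimethylsilyl)pent-4-yn-1-yl 2-methylpropanoate, both epimers at ring C5 (= C11) | C[Si](C)(C)C#CCC[C@H](OC(=O)C(C)C)[C@@]1(C)C=C(C)CC(COCc2ccccc2)C1=O | intermediate
13 | 5-(phenylselanyl) derivative of 12 | C[Si](C)(C)C#CCC[C@H](OC(=O)C(C)C)[C@@]1(C)C=C(C)CC([Se]c2ccccc2)(COCc2ccccc2)C1=O | intermediate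
14 | (1S)-1-[(1R)-5-[(benzyloxy)methyl]-1,3-dimethyl-6-oxocyclohexa-2,4-dien-1-yl]-5-(trimethylsilyl)pent-4-yn-1-yl 2-methylpropanoate (dienone) | C[Si](C)(C)C#CCC[C@H](OC(=O)C(C)C)[C@@]1(C)C=C(C)C=C(COCc2ccccc2)C1=O | intermediate
15 | 3-methylbutanoic acid | CC(C)CC(=O)O | starting material
16 | vinyl acetate | CC(=O)OC=C | starting material
17 | vinyl 3-methylbutanoate | C=COC(=O)CC(C)C | intermediate
18 | 1-[(benzyloxy)methyl]-3,5-dimethyl-3-[(1S)-1-(2-methylpropanoyloxy)-5-(trimethylsilyl)pent-4-yn-1-yl]-2-oxobicyclo[2.2.2]oct-5-en-7-yl 3-methylbutanoate; ester at C7 and side chain at C3 both syn to the C5=C6 bridge (bicycle C1, C2, C3, C4, C7, C8 = briarane C11, C10, C1, C14, C12, C13) | C[Si](C)(C)C#CCC[C@H](OC(=O)C(C)C)[C@@]2(C)[C@@H]3C[C@@H](OC(=O)CC(C)C)[C@](C=C3C)(COCc4ccccc4)C2=O | intermediate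
19 | 18 with the C10 ketone replaced by C10=CH2 (2-methylidene) | C[Si](C)(C)C#CCC[C@H](OC(=O)C(C)C)[C@@]2(C)[C@@H]3C[C@@H](OC(=O)CC(C)C)[C@](C=C3C)(COCc4ccccc4)C2=C | intermediate
20 | 2-(hydroxymethyl) analogue of 18 (C9–OH), both C10 epimers | C[Si](C)(C)C#CCC[C@H](OC(=O)C(C)C)[C@@]2(C)[C@@H]3C[C@@H](OC(=O)CC(C)C)[C@](C=C3C)(COCc4ccccc4)C2CO | intermediate
21 | 2-formyl analogue of 18, both C10 epimers | C[Si](C)(C)C#CCC[C@H](OC(=O)C(C)C)[C@@]2(C)[C@@H]3C[C@@H](OC(=O)CC(C)C)[C@](C=C3C)(COCc4ccccc4)C2C=O | intermediate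
22 | 2-formyl analogue of 18 with the formyl group (C9) anti to the C2 side chain and syn to the C12–C13 bridge | C[Si](C)(C)C#CCC[C@H](OC(=O)C(C)C)[C@@]2(C)[C@@H]3C[C@@H](OC(=O)CC(C)C)[C@](C=C3C)(COCc4ccccc4)[C@@H]2C=O | intermediate
23 | (S)-2,2-dimethyl-1,3-dioxolane-4-carbaldehyde | O=C[C@@H]1COC(C)(C)O1 | starting material
24 | (R)-4-ethynyl-2,2-dimethyl-1,3-dioxolane | C#C[C@@H]1COC(C)(C)O1 | intermediate
25 | (S)-2,2-dimethyl-4-[1-(triethylsilyl)ethenyl]-1,3-dioxolane | C=C([Si](CC)(CC)CC)[C@@H]1COC(C)(C)O1 | intermediate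
26 | (S)-4-(1-iodoethenyl)-2,2-dimethyl-1,3-dioxolane | C=C(I)[C@@H]1COC(C)(C)O1 | intermediate
27 | 22 with CHO replaced by (9S)-CH(OH)–C8(=CH2)–(2,2-dimethyl-1,3-dioxolan-4-yl), dioxolane centre as in 26 | C[Si](C)(C)C#CCC[C@H](OC(=O)C(C)C)[C@@]2(C)[C@@H]3C[C@@H](OC(=O)CC(C)C)[C@](C=C3C)(COCc4ccccc4)[C@@H]2[C@H](O)C(=C)[C@@H]5COC(C)(C)O5 | intermediate
28 | C9 acetate of 27 | C[Si](C)(C)C#CCC[C@H](OC(=O)C(C)C)[C@@]2(C)[C@@H]3C[C@@H](OC(=O)CC(C)C)[C@](C=C3C)(COCc4ccccc4)[C@@H]2[C@H](OC(C)=O)C(=C)[C@@H]5COC(C)(C)O5 | intermediate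
29 | C6,C7-diol from 28 | C[Si](C)(C)C#CCC[C@H](OC(=O)C(C)C)[C@@]2(C)[C@@H]3C[C@@H](OC(=O)CC(C)C)[C@](C=C3C)(COCc4ccccc4)[C@@H]2[C@H](OC(C)=O)C(=C)[C@@H](O)CO | intermediate
30 | C6 tert-butyldiphenylsilyl ether of 29 (C7–OH free) | C[Si](C)(C)C#CCC[C@H](OC(=O)C(C)C)[C@@]2(C)[C@@H]3C[C@@H](OC(=O)CC(C)C)[C@](C=C3C)(COCc4ccccc4)[C@@H]2[C@H](OC(C)=O)C(=C)[C@@H](O)CO[Si](c5ccccc5)(c6ccccc6)C(C)(C)C | intermediate
31 | C7 2-bromopropanoate of 30 | C[Si](C)(C)C#CCC[C@H](OC(=O)C(C)C)[C@@]2(C)[C@@H]3C[C@@H](OC(=O)CC(C)C)[C@](C=C3C)(COCc4ccccc4)[C@@H]2[C@H](OC(C)=O)C(=C)[C@@H](OC(=O)C(C)Br)CO[Si](c5ccccc5)(c6ccccc6)C(C)(C)C | intermediate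
32 | ring-A cyclohexane after bridge cleavage: C14 acetyl, C11 formyl and CH2OBn, C12 O-isovaleryl, C2 O-isobutyryl, C9 OAc, C8 ketone, C7 O-(2-bromopropanoyl), C6 O-TBDPS, C5≡C16–SiMe3 | C[Si](C)(C)C#CCC[C@H](OC(=O)C(C)C)[C@@]2(C)[C@@H](C(C)=O)C[C@@H](OC(=O)CC(C)C)[C@](C=O)(COCc4ccccc4)[C@@H]2[C@H](OC(C)=O)C(=O)[C@@H](OC(=O)C(C)Br)CO[Si](c5ccccc5)(c6ccccc6)C(C)(C)C | intermediate
33 | β-hydroxy-γ-lactone from 32 (C8–OH cis to C6 and to the C17 methyl) | C[Si](C)(C)C#CCC[C@H](OC(=O)C(C)C)[C@@]2(C)[C@@H](C(C)=O)C[C@@H](OC(=O)CC(C)C)[C@](C=O)(COCc4ccccc4)[C@@H]2[C@H](OC(C)=O)[C@]7(O)[C@@H](C)C(=O)O[C@H]7CO[Si](c5ccccc5)(c6ccccc6)C(C)(C)C | intermediate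
34 | C14 acetate, C11 formate from 33 | C[Si](C)(C)C#CCC[C@H](OC(=O)C(C)C)[C@@]2(C)[C@@H](OC(C)=O)C[C@@H](OC(=O)CC(C)C)[C@](OC=O)(COCc4ccccc4)[C@@H]2[C@H](OC(C)=O)[C@]7(O)[C@@H](C)C(=O)O[C@H]7CO[Si](c5ccccc5)(c6ccccc6)C(C)(C)C | intermediate
35 | C14 acetate with free C11–OH and C20–OBn | C[Si](C)(C)C#CCC[C@H](OC(=O)C(C)C)[C@@]2(C)[C@@H](OC(C)=O)C[C@@H](OC(=O)CC(C)C)[C@](O)(COCc4ccccc4)[C@@H]2[C@H](OC(C)=O)[C@]7(O)[C@@H](C)C(=O)O[C@H]7CO[Si](c5ccccc5)(c6ccccc6)C(C)(C)C | intermediate
36 | C11,C20-diol | C[Si](C)(C)C#CCC[C@H](OC(=O)C(C)C)[C@@]2(C)[C@@H](OC(C)=O)C[C@@H](OC(=O)CC(C)C)[C@](O)(CO)[C@@H]2[C@H](OC(C)=O)[C@]7(O)[C@@H](C)C(=O)O[C@H]7CO[Si](c5ccccc5)(c6ccccc6)C(C)(C)C | intermediate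
37 | C20 mesylate of 36 | C[Si](C)(C)C#CCC[C@H](OC(=O)C(C)C)[C@@]2(C)[C@@H](OC(C)=O)C[C@@H](OC(=O)CC(C)C)[C@](O)(COS(C)(=O)=O)[C@@H]2[C@H](OC(C)=O)[C@]7(O)[C@@H](C)C(=O)O[C@H]7CO[Si](c5ccccc5)(c6ccccc6)C(C)(C)C | intermediate
38 | C11,C20-epoxide (C6 O-TBDPS, C5≡C16–SiMe3) | C[Si](C)(C)C#CCC[C@H](OC(=O)C(C)C)[C@@]2(C)[C@@H](OC(C)=O)C[C@@H](OC(=O)CC(C)C)[C@]3(CO3)[C@@H]2[C@H](OC(C)=O)[C@]7(O)[C@@H](C)C(=O)O[C@H]7CO[Si](c5ccccc5)(c6ccccc6)C(C)(C)C | intermediate
39 | epoxide with C6–OH and terminal alkyne C5≡C16H | C#CCC[C@H](OC(=O)C(C)C)[C@@]2(C)[C@@H](OC(C)=O)C[C@@H](OC(=O)CC(C)C)[C@]3(CO3)[C@@H]2[C@H](OC(C)=O)[C@]7(O)[C@@H](C)C(=O)O[C@H]7CO | intermediate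
40 | C5 triethylsilyl 5(16)-alkene from 39 | C=C([Si](CC)(CC)CC)CC[C@H](OC(=O)C(C)C)[C@@]2(C)[C@@H](OC(C)=O)C[C@@H](OC(=O)CC(C)C)[C@]3(CO3)[C@@H]2[C@H](OC(C)=O)[C@]7(O)[C@@H](C)C(=O)O[C@H]7CO | intermediate
41 | C5 iodo 5(16)-alkene with C6–OH | C=C(I)CC[C@H](OC(=O)C(C)C)[C@@]2(C)[C@@H](OC(C)=O)C[C@@H](OC(=O)CC(C)C)[C@]3(CO3)[C@@H]2[C@H](OC(C)=O)[C@]7(O)[C@@H](C)C(=O)O[C@H]7CO | intermediate
42 | C6 aldehyde of 41 | C=C(I)CC[C@H](OC(=O)C(C)C)[C@@]2(C)[C@@H](OC(C)=O)C[C@@H](OC(=O)CC(C)C)[C@]3(CO3)[C@@H]2[C@H](OC(C)=O)[C@]7(O)[C@@H](C)C(=O)O[C@H]7C=O | intermediate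
43 | (6R)-6-hydroxy analogue of the target (OH in place of Cl, opposite configuration at C6) | C=C1CC[C@H](OC(=O)C(C)C)[C@@]2(C)[C@@H](OC(C)=O)C[C@@H](OC(=O)CC(C)C)[C@]3(CO3)[C@@H]2[C@H](OC(C)=O)[C@]2(O)[C@@H](C)C(=O)O[C@H]2[C@@H]1O | intermediate
44 | CNP0194902.1; (1S,2S,6S,7R,8R,9S,10S,11R,12R,14S,17R) in briarane numbering | C=C1CC[C@H](OC(=O)C(C)C)[C@@]2(C)[C@@H](OC(C)=O)C[C@@H](OC(=O)CC(C)C)[C@]3(CO3)[C@@H]2[C@H](OC(C)=O)[C@]2(O)[C@@H](C)C(=O)O[C@H]2[C@H]1Cl | target

**Totals**
Total step count: 30. Longest linear sequence: 27 steps (steps 1–8, 10–13, 16–30).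

**Steps most likely to fail**

Step 10. The enol ester is a weak dienophile, so thermal rearrangement of the dienone, intramolecular cycloaddition with the alkyne, or loss of facial control may outrun the desired addition. The fallback sets out from 14 and uses a normal-electron-demand cycloaddition followed by oxygen insertion. Isovaleraldehyde and vinylmagnesium bromide (THF, −78 °C) give 5-methylhex-1-en-3-ol F1, which Dess–Martin periodinane oxidises to 5-methylhex-1-en-3-one F2. Heating 14 with F2 (toluene, 80 °C) should give the endo ketone adduct F3 with the same regiochemistry. Baeyer–Villiger oxidation with bis(trimethylsilyl) peroxide and TMSOTf (cat.) in CH2Cl2 at −30 °C tolerates the alkene; secondary C12 migrates with retention, and the route is rejoined at 18.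

Step 22. The zinc enolate may add to the C11 aldehyde or the C14 methyl ketone, or be protonated, before the five-membered ring closes. The fallback sets out from 31 and removes the competing carbonyl groups first. One equivalent of ozone (CH2Cl2, −78 °C; Me2S) should cleave only the strained, electron-rich bridge to give the acetyl formyl alkene F4. mCPBA/NaHCO3 then gives the C14 acetate C11 formate F5, whose remaining alkene is deactivated by two allylic acyloxy groups. A second ozonolysis gives the C8 ketone F6, now the only ketone or aldehyde in the molecule. Zinc-mediated closure of F6 gives 34, and KHCO3/MeOH rejoins the route at 35.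

Step 29. Intermolecular coupling may compete with closure of the medium ring, and the ring-forming transition state may override the ligand, so that facial control at C6 is lost.

Further compounds
F1 | step 10 | 5-methylhex-1-en-3-ol | C=CC(O)CC(C)C
F2 | step 10 | 5-methylhex-1-en-3-one | C=CC(=O)CC(C)C
F3 | step 10 | 18 with the C12 isovalerate replaced by an endo 3-methylbutanoyl group | C[Si](C)(C)C#CCC[C@H](OC(=O)C(C)C)[C@@]2(C)[C@@H]3C[C@@H](C(=O)CC(C)C)[C@](C=C3C)(COCc4ccccc4)C2=O
F4 | step 22 | 31 after cleavage of the bridge only (C14 acetyl, C11 formyl, C8=CH2 intact) | C[Si](C)(C)C#CCC[C@H](OC(=O)C(C)C)[C@@]2(C)[C@@H](C(C)=O)C[C@@H](OC(=O)CC(C)C)[C@](C=O)(COCc4ccccc4)[C@@H]2[C@H](OC(C)=O)C(=C)[C@@H](OC(=O)C(C)Br)CO[Si](c5ccccc5)(c6ccccc6)C(C)(C)C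
F5 | step 22 | C14 acetate C11 formate with C8=CH2 intact | C[Si](C)(C)C#CCC[C@H](OC(=O)C(C)C)[C@@]2(C)[C@@H](OC(C)=O)C[C@@H](OC(=O)CC(C)C)[C@](OC=O)(COCc4ccccc4)[C@@H]2[C@H](OC(C)=O)C(=C)[C@@H](OC(=O)C(C)Br)CO[Si](c5ccccc5)(c6ccccc6)C(C)(C)C
F6 | step 22 | C14 acetate C11 formate C8 ketone bromo ester | C[Si](C)(C)C#CCC[C@H](OC(=O)C(C)C)[C@@]2(C)[C@@H](OC(C)=O)C[C@@H](OC(=O)CC(C)C)[C@](OC=O)(COCc4ccccc4)[C@@H]2[C@H](OC(C)=O)C(=O)[C@@H](OC(=O)C(C)Br)CO[Si](c5ccccc5)(c6ccccc6)C(C)(C)C
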